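Each cyclohexene ring (C1 = diene-bearing sp2 carbon, C2 = ring CH, C3 = quaternary carbon, C4 = carbinol, C5 and C6 = the CH2 pair) is traced back to a 4-silyloxy-3-methylcyclohex-2-enone, whose C1 carbonyl and C4 oxygen flank the C5–C6 ethano bridge. This 1,4-dioxygenated C1–C4 array is 4-methylfuran-2(5H)-one in disguise: its γ-anion and allyl acrylate unite in one anionic [4+2] (Michael–Dieckmann) operation that forges C4–C5 and C6–C1, while the lactone oxygens become the C1 ketone and the C4 hydroxyl. anti-Selective cuprate addition then sets C3 and delivers a regiodefined C1 triflate. Shi epoxidation, Stille coupling and copper-mediated dimerisation complete the twofold-symmetric tetraene.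

Key step: step 1

Remark (assumption): Candida antarctica lipase B is assumed to follow Kazlauskas' rule on 8 and acylate the (R)-alcohol, leaving the (S)-alcohol; should the sense be opposite, the acetate fraction would be carried on after mild deacetylation.
Remark (supply): compounds 1, 2, 11 and 17 are taken as commercial.

Step 1
Reactants: 1 4-methylfuran-2(5H)-one; 2 allyl acrylate
Product: 6 allyl 5-hydroxy-4-methyl-2-oxocyclohex-3-ene-1-carboxylate (racemic; epimers at the ester-bearing carbon), via lithium 4-methylfuran-2-olate 3 (not isolated), via ester enolate of the Michael adduct 4 (not isolated), via oxa-bridged lithium alkoxide 5 (not isolated)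
Conditions: LiN(SiMe3)2 (1.05 equiv), THF, −78 °C; then 2 (1.0 equiv, slow addition), −78 to 23 °C; AcOH
Reagents that add atoms: none
Why: LiN(SiMe3)2 removes a γ-proton of 1 to give the aromatic 2-oxidofuran 3, whose O-bearing carbon (future ring C4) adds to the β-carbon of 2 (future C5) in a vinylogous Michael reaction; the ester enolate 4 (future C6) then acylates itself on the lactone carbonyl (future C1), and the strained 7-oxabicyclo[2.2.1]heptene alkoxide 5 collapses by expelling the ring oxygen as the C4 alkoxide, the cascade ending at the stabilised β-keto ester enolate. The closest known reaction type is the Hauser–Kraus (Sammes) anionic [4+2] annulation of phthalide anions, of which this is the non-benzo version; formally it is a Diels–Alder addition of a 2-oxyfuran across its 2- and 5-positions followed by opening of the oxygen bridge. The six-membered carbocycle is closed by a 6-exo-trig Dieckmann attack of the enolate on the lactone C=O (5-exo-trig with respect to the transient oxolane ring), which the Z-locked ring alkene of the butenolide holds within reach. Two stereocentres arise: C4 forms without control (racemic, resolved in step 3), and the ester-bearing C6 is epimerisable and is erased in step 2. The step needs γ- over α-attack of the ambident dienolate, which the soft acrylate acceptor and the aromatic furanolate should secure, and it needs ring closure to prevail over acrylate oligomerisation, which slow addition of one equivalent at −78 °C addresses. Proton transfer from the remaining γ-CH of 4 to give a 5-substituted furanolate is a reversible detour, because only the β-keto ester enolate is a thermodynamic sink.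

Step 2
Reactants: 6 allyl 5-hydroxy-4-methyl-2-oxocyclohex-3-ene-1-carboxylate
Product: 8 rac-4-hydroxy-3-methylcyclohex-2-en-1-one, via β-keto acid 7 (not isolated)
Conditions: Pd(PPh3)4 (3 mol%), morpholine (2 equiv), THF, 23 °C
Reagents that add atoms: none
Why: Tsuji–Trost deallylation, in which zerovalent palladium ionises the allyl ester to a π-allyl complex that morpholine captures, frees β-keto acid 7, which loses CO2 spontaneously under neutral conditions that leave the γ-hydroxy enone untouched; the ester-bearing centre becomes CH2 and no stereocentre is set.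

Step 3
Reactants: 8 rac-4-hydroxy-3-methylcyclohex-2-en-1-one
Product: 9 (S)-4-hydroxy-3-methylcyclohex-2-en-1-one
Conditions: Candida antarctica lipase B (immobilised), vinyl acetate, t-BuOMe, 30 °C, stopped just past half conversion; chromatography
Reagents that add atoms: none
Why: Enzymatic kinetic resolution by a lipase (serine hydrolase), which should acetylate the (R)-alcohol faster, as Kazlauskas' rule predicts for a carbinol flanked by the large C3 sp2 carbon and the medium C5 methylene, so that unreacted (S)-9 remains in high enantiomeric purity and fixes the C4 configuration of the target.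

Step 4
Reactants: 9 (S)-4-hydroxy-3-methylcyclohex-2-en-1-one
Product: 10 (S)-4-[(tert-butyldimethylsilyl)oxy]-3-methylcyclohex-2-en-1-one
Conditions: t-BuMe2SiCl, imidazole, DMF, 23 °C
Reagents that add atoms: tert-butyldimethylsilyl chloride, CC(C)(C)[Si](C)(C)Cl
Why: Standard silylation of the secondary allylic alcohol gives a bulky, poorly leaving silyl ether that resists cuprate-induced γ-elimination and shields one enone face in step 5, without touching the stereocentre.

Step 5
Reactants: 10 (S)-4-[(tert-butyldimethylsilyl)oxy]-3-methylcyclohex-2-en-1-one; 11 5-bromo-2-methylpent-2-ene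
Product: 15 (3S,4S)-4-[(tert-butyldimethylsilyl)oxy]-3-methyl-3-(4-methylpent-3-en-1-yl)cyclohex-1-en-1-yl trifluoromethanesulfonate, via Grignard reagent 12 (not isolated), via trimethylsilyl enol ether 13 (not isolated), via lithium enolate 14 (not isolated)
Conditions: 11, Mg, THF, 23 °C; CuBr·SMe2 (20 mol%), Me3SiCl, HMPA, then 10, THF, −78 to −40 °C; crude 13, MeLi, THF, 0 °C; PhNTf2, −78 to 23 °C
Reagents that add atoms: N-phenylbis(trifluoromethanesulfonimide), O=S(=O)(N(c1ccccc1)S(=O)(=O)C(F)(F)F)C(F)(F)F
Why: Copper-catalysed, Me3SiCl-accelerated conjugate addition of Grignard reagent 12 should deliver the homoprenyl group to C3 anti to the adjacent C4 silyloxy group, setting the quaternary centre as (S) with methyl cis to oxygen, and the regiodefined silyl enol ether 13 is converted by MeLi into enolate 14 and O-triflated by PhNTf2, so the C1=C2 double bond and its coupling handle are fixed without a regiochemical choice.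

Step 6
Reactants: 15 (3S,4S)-4-[(tert-butyldimethylsilyl)oxy]-3-methyl-3-(4-methylpent-3-en-1-yl)cyclohex-1-en-1-yl trifluoromethanesulfonate
Product: 16 (3S,4S)-4-[(tert-butyldimethylsilyl)oxy]-3-{2-[(2R)-3,3-dimethyloxiran-2-yl]ethyl}-3-methylcyclohex-1-en-1-yl trifluoromethanesulfonate
Conditions: D-fructose-derived Shi ketone (0.3 equiv), Oxone (2KHSO5·KHSO4·K2SO4), K2CO3, Bu4NHSO4 (cat.), MeCN–CH2(OMe)2–aq. Na2B4O7 buffer, 0 °C
Reagents that add atoms: potassium peroxymonosulfate (active component of Oxone), OOS(=O)(=O)[O-].[K+]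
Why: Shi asymmetric epoxidation, in which the chiral dioxirane formed from the ketone attacks the electron-rich trisubstituted side-chain olefin through the spiro transition state, is expected to give the (R)-epoxide under reagent control while the electron-poor enol triflate double bond stays intact.

Step 7
Reactants: 16 epoxy triflate; 17 (E)-1,2-bis(tributylstannyl)ethene
Product: 18 tributyl{(E)-2-[(3S,4S)-4-[(tert-butyldimethylsilyl)oxy]-3-{2-[(2R)-3,3-dimethyloxiran-2-yl]ethyl}-3-methylcyclohex-1-en-1-yl]ethenyl}stannane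
Conditions: 17 (3 equiv), Pd2(dba)3 (2.5 mol%), AsPh3 (20 mol%), NMP, 40 °C
Reagents that add atoms: none
Why: Stille coupling, by oxidative addition of zerovalent palladium to the alkenyl triflate, transmetalation with one tin terminus of 17 (used in excess to suppress double coupling) and reductive elimination, gives the (E)-dienylstannane with retention of olefin geometry under neutral conditions that spare epoxide and silyl ether.

Step 8
Reactants: 18 dienylstannane (two molecules)
Product: 19 (1E,3E)-1,4-bis[(3S,4S)-4-[(tert-butyldimethylsilyl)oxy]-3-{2-[(2R)-3,3-dimethyloxiran-2-yl]ethyl}-3-methylcyclohex-1-en-1-yl]buta-1,3-diene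
Conditions: CuCl (3 equiv), DMF, 23 °C, dark, argon
Reagents that add atoms: none
Why: Copper-mediated oxidative homocoupling of alkenylstannanes (Piers type) proceeds by tin-to-copper transmetalation to a dienylcopper species that dimerises with retention of E geometry, forming the central bond of the (E,E)-tetraene under neutral conditions and leaving every stereocentre untouched.

Step 9
Reactants: 19 bis-silyl ether
Product: 20 (1E,3E)-1,4-bis[(3S,4S)-3-{2-[(2R)-3,3-dimethyloxiran-2-yl]ethyl}-4-hydroxy-3-methylcyclohex-1-en-1-yl]buta-1,3-diene (target)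
Conditions: Bu4NF, THF, 23 to 45 °C, dark
Reagents that add atoms: none
Why: Fluoride-mediated cleavage of the two secondary silyl ethers, driven by Si–F bond formation, occurs under mildly basic conditions that spare the trisubstituted epoxides and the tetraene, and affects no stereocentre.

Compound list
1 | 4-methylfuran-2(5H)-one | CC1=CC(=O)OC1 | starting material
2 | allyl acrylate (prop-2-en-1-yl prop-2-enoate) | C=CC(=O)OCC=C | starting material
3 | lithium 4-methylfuran-2-olate | Cc1coc([O-])c1.[Li+] | intermediate (not isolated)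
4 | lithium ester enolate of allyl 3-(3-methyl-5-oxo-2,5-dihydrofuran-2-yl)propanoate (racemic) | CC1=CC(=O)OC1CC=C([O-])OCC=C.[Li+] | intermediate (not isolated)
5 | lithium alkoxide of allyl 1-hydroxy-5-methyl-7-oxabicyclo[2.2.1]hept-5-ene-2-carboxylate (racemic) | [O-]C12C=C(C)C(O1)CC2C(=O)OCC=C.[Li+] | intermediate (not isolated)
6 | allyl 5-hydroxy-4-methyl-2-oxocyclohex-3-ene-1-carboxylate (racemic, epimer mixture) | O=C1C=C(C)C(O)CC1C(=O)OCC=C | intermediate
7 | 5-hydroxy-4-methyl-2-oxocyclohex-3-ene-1-carboxylic acid (racemic) | O=C1C=C(C)C(O)CC1C(=O)O | intermediate (not isolated)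
8 | rac-4-hydroxy-3-methylcyclohex-2-en-1-one | CC1=CC(=O)CCC1O | intermediate
9 | (S)-4-hydroxy-3-methylcyclohex-2-en-1-one | CC1=CC(=O)CC[C@@H]1O | intermediate
10 | (S)-4-[(tert-butyldimethylsilyl)oxy]-3-methylcyclohex-2-en-1-one | CC1=CC(=O)CC[C@@H]1O[Si](C)(C)C(C)(C)C | intermediate
11 | 5-bromo-2-methylpent-2-ene | CC(C)=CCCBr | starting material
12 | (4-methylpent-3-en-1-yl)magnesium bromide | CC(C)=CCC[Mg]Br | intermediate (not isolated)
13 | (3S,4S)-4-[(tert-butyldimethylsilyl)oxy]-3-methyl-3-(4-methylpent-3-en-1-yl)-1-[(trimethylsilyl)oxy]cyclohex-1-ene | CC(C)=CCC[C@@]1(C)C=C(O[Si](C)(C)C)CC[C@@H]1O[Si](C)(C)C(C)(C)C | intermediate (not isolated)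
14 | lithium (3S,4S)-4-[(tert-butyldimethylsilyl)oxy]-3-methyl-3-(4-methylpent-3-en-1-yl)cyclohex-1-en-1-olate | CC(C)=CCC[C@@]1(C)C=C([O-])CC[C@@H]1O[Si](C)(C)C(C)(C)C.[Li+] | intermediate (not isolated)
15 | (3S,4S)-4-[(tert-butyldimethylsilyl)oxy]-3-methyl-3-(4-methylpent-3-en-1-yl)cyclohex-1-en-1-yl trifluoromethanesulfonate | CC(C)=CCC[C@@]1(C)C=C(OS(=O)(=O)C(F)(F)F)CC[C@@H]1O[Si](C)(C)C(C)(C)C | intermediate
16 | (3S,4S)-4-[(tert-butyldimethylsilyl)oxy]-3-{2-[(2R)-3,3-dimethyloxiran-2-yl]ethyl}-3-methylcyclohex-1-en-1-yl trifluoromethanesulfonate | CC1(C)O[C@@H]1CC[C@@]1(C)C=C(OS(=O)(=O)C(F)(F)F)CC[C@@H]1O[Si](C)(C)C(C)(C)C | intermediate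
17 | (E)-1,2-bis(tributylstannyl)ethene | CCCC[Sn](CCCC)(CCCC)/C=C/[Sn](CCCC)(CCCC)CCCC | starting material
18 | tributyl{(E)-2-[(3S,4S)-4-[(tert-butyldimethylsilyl)oxy]-3-{2-[(2R)-3,3-dimethyloxiran-2-yl]ethyl}-3-methylcyclohex-1-en-1-yl]ethenyl}stannane | CC1(C)O[C@@H]1CC[C@@]1(C)C=C(/C=C/[Sn](CCCC)(CCCC)CCCC)CC[C@@H]1O[Si](C)(C)C(C)(C)C | intermediate
19 | (1E,3E)-1,4-bis[(3S,4S)-4-[(tert-butyldimethylsilyl)oxy]-3-{2-[(2R)-3,3-dimethyloxiran-2-yl]ethyl}-3-methylcyclohex-1-en-1-yl]buta-1,3-diene | CC1(C)O[C@@H]1CC[C@@]1(C)C=C(/C=C/C=C/C2=C[C@](C)(CC[C@H]3OC3(C)C)[C@@H](O[Si](C)(C)C(C)(C)C)CC2)CC[C@@H]1O[Si](C)(C)C(C)(C)C | intermediate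
20 | (1E,3E)-1,4-bis[(3S,4S)-3-{2-[(2R)-3,3-dimethyloxiran-2-yl]ethyl}-4-hydroxy-3-methylcyclohex-1-en-1-yl]buta-1,3-diene | CC1(C)O[C@@H]1CC[C@@]1(C)C=C(/C=C/C=C/C2=C[C@](C)(CC[C@H]3OC3(C)C)[C@@H](O)CC2)CC[C@@H]1O | target

Total step count: 9. Longest linear sequence: 9 steps (from 1; compounds 2, 11 and 17 enter as purchased materials).

Steps most likely to fail

Step 1. The ambident dienolate may attack through its α-carbon, or anionic oligomerisation of the acrylate may outrun the Dieckmann closure. The fallback replaces the anionic cascade by a neutral cycloaddition that forms the same two bonds; it sets out from 1 and returns at 8. Compound 1 is silylated (t-BuMe2SiOTf, Et3N, CH2Cl2) to tert-butyl(dimethyl)[(4-methylfuran-2-yl)oxy]silane F1. Thermal Diels–Alder reaction of F1 with phenyl vinyl sulfone (toluene, 80 °C), its regiochemistry directed by the 2-silyloxy donor, gives 1-[(tert-butyldimethylsilyl)oxy]-5-methyl-2-(phenylsulfonyl)-7-oxabicyclo[2.2.1]hept-5-ene F2. Fluoride (Bu4NF, AcOH, THF) removes the bridgehead silyl group, and the oxygen bridge opens to 4-hydroxy-3-methyl-6-(phenylsulfonyl)cyclohex-2-en-1-one F3. Radical desulfonylation of this α-sulfonyl ketone (Bu3SnH, AIBN, toluene, 80 °C) gives 8.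

Step 5. Conjugate addition at the fully substituted β-carbon next to the silyloxy-bearing carbon may be sluggish, with competing 1,2-addition and erosion of the anti facial preference. The fallback uses the smaller, more reactive allyl nucleophile and builds the side chain afterwards; it sets out from 10 and returns at 15.
- Allylmagnesium bromide, CuBr·SMe2 and Me3SiCl convert 10 into (3S,4S)-3-allyl-4-[(tert-butyldimethylsilyl)oxy]-3-methyl-1-[(trimethylsilyl)oxy]cyclohex-1-ene F4.
- MeLi gives lithium (3S,4S)-3-allyl-4-[(tert-butyldimethylsilyl)oxy]-3-methylcyclohex-1-en-1-olate F5, and PhNTf2 gives (3S,4S)-3-allyl-4-[(tert-butyldimethylsilyl)oxy]-3-methylcyclohex-1-en-1-yl trifluoromethanesulfonate F6.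
- Hydroboration of the terminal olefin with 9-BBN gives the B-alkyl-9-borabicyclo[3.3.1]nonane F7, which NaBO3·4H2O oxidises to (3S,4S)-4-[(tert-butyldimethylsilyl)oxy]-3-(3-hydroxypropyl)-3-methylcyclohex-1-en-1-yl trifluoromethanesulfonate F8.
- Dess–Martin oxidation gives (3S,4S)-4-[(tert-butyldimethylsilyl)oxy]-3-methyl-3-(3-oxopropyl)cyclohex-1-en-1-yl trifluoromethanesulfonate F9, and Wittig olefination with isopropylidenetriphenylphosphorane gives 15.

Step 8. Tin-to-copper transmetalation of the tributylstannane may be slow, allowing protodestannylation or loss of E geometry in the dienylcopper intermediate. The fallback replaces oxidative homocoupling by a cross-coupling; it sets out from 18 and returns at 19. Half of 18 is treated with I2 (CH2Cl2, 0 °C) to give tert-butyl{[(1S,2S)-2-{2-[(2R)-3,3-dimethyloxiran-2-yl]ethyl}-4-[(E)-2-iodoethenyl]-2-methylcyclohex-3-en-1-yl]oxy}dimethylsilane F10. Stille coupling of F10 with the other half of 18 (Pd2(dba)3, AsPh3, NMP, 23 °C) gives 19.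

Further compounds
F1 | step 1 | tert-butyl(dimethyl)[(4-methylfuran-2-yl)oxy]silane | Cc1coc(O[Si](C)(C)C(C)(C)C)c1
F2 | step 1 | 1-[(tert-butyldimethylsilyl)oxy]-5-methyl-2-(phenylsulfonyl)-7-oxabicyclo[2.2.1]hept-5-ene (racemic) | CC1=CC2(O[Si](C)(C)C(C)(C)C)OC1CC2S(=O)(=O)c1ccccc1
F3 | step 1 | 4-hydroxy-3-methyl-6-(phenylsulfonyl)cyclohex-2-en-1-one (racemic) | CC1=CC(=O)C(S(=O)(=O)c2ccccc2)CC1O
F4 | step 5 | (3S,4S)-3-allyl-4-[(tert-butyldimethylsilyl)oxy]-3-methyl-1-[(trimethylsilyl)oxy]cyclohex-1-ene | C=CC[C@@]1(C)C=C(O[Si](C)(C)C)CC[C@@H]1O[Si](C)(C)C(C)(C)C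
F5 | step 5 | lithium (3S,4S)-3-allyl-4-[(tert-butyldimethylsilyl)oxy]-3-methylcyclohex-1-en-1-olate | C=CC[C@@]1(C)C=C([O-])CC[C@@H]1O[Si](C)(C)C(C)(C)C.[Li+]
F6 | step 5 | (3S,4S)-3-allyl-4-[(tert-butyldimethylsilyl)oxy]-3-methylcyclohex-1-en-1-yl trifluoromethanesulfonate | C=CC[C@@]1(C)C=C(OS(=O)(=O)C(F)(F)F)CC[C@@H]1O[Si](C)(C)C(C)(C)C
F7 | step 5 | (3S,4S)-3-[3-(9-borabicyclo[3.3.1]nonan-9-yl)propyl]-4-[(tert-butyldimethylsilyl)oxy]-3-methylcyclohex-1-en-1-yl trifluoromethanesulfonate | C1CCC2CCCC1B2CCC[C@@]1(C)C=C(OS(=O)(=O)C(F)(F)F)CC[C@@H]1O[Si](C)(C)C(C)(C)C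
F8 | step 5 | (3S,4S)-4-[(tert-butyldimethylsilyl)oxy]-3-(3-hydroxypropyl)-3-methylcyclohex-1-en-1-yl trifluoromethanesulfonate | OCCC[C@@]1(C)C=C(OS(=O)(=O)C(F)(F)F)CC[C@@H]1O[Si](C)(C)C(C)(C)C
F9 | step 5 | (3S,4S)-4-[(tert-butyldimethylsilyl)oxy]-3-methyl-3-(3-oxopropyl)cyclohex-1-en-1-yl trifluoromethanesulfonate | O=CCC[C@@]1(C)C=C(OS(=O)(=O)C(F)(F)F)CC[C@@H]1O[Si](C)(C)C(C)(C)C
F10 | step 8 | tert-butyl{[(1S,2S)-2-{2-[(2R)-3,3-dimethyloxiran-2-yl]ethyl}-4-[(E)-2-iodoethenyl]-2-methylcyclohex-3-en-1-yl]oxy}dimethylsilane | CC1(C)O[C@@H]1CC[C@@]1(C)C=C(/C=C/I)CC[C@@H]1O[Si](C)(C)C(C)(C)C
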